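The ring nitrogen N1 and C6 (the carbon bearing the CH2C(=O)NH arm) are the fusion atoms shared by the tetrahydropyridine and the 13-membered lactam, and the cis C3=C4 olefin lies in the six-membered ring only; opening N1–C6 and C3=C4 unravels both rings to one chain. The key step closes them in one flask: Z-selective macrocyclic olefin metathesis forms the 17-membered perimeter ring (C3=C4), then the secondary amine displaces a C6 mesylate across that ring with inversion (N1–C6). Its precursor is an acyclic diene amino mesylate whose stereocentres come from a sulfinimine Mannich addition (C2, the oxoheptyl-bearing carbon) and a chiral-pool chlorohydrin ester (C6).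

Key step: step 11

Remark: ring positions are numbered N1, C2 (2-oxoheptyl), C3=C4, C5, C6 (CH2C(=O)NH arm); in this numbering the target is the trans-(2S,6R) isomer, and compounds 1, 2, 4, 8, 10, 12 and 14 are taken as commercial.

Step 1
Reactants: 1 acrolein; 2 (R)-tert-butanesulfinamide
Product: 3 (R,E)-N-(prop-2-en-1-ylidene)-2-methylpropane-2-sulfinamide
Conditions: Ti(OEt)4, THF, rt
Reagents that add atoms: none
Why: Ti(IV)-mediated condensation of the aldehyde with the sulfinamide (sulfinimine formation) should give the E aldimine, the sulfur stereocentre being carried in unchanged from 2.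

Step 2
Reactants: 4 heptan-2-one; 3 sulfinimine
Product: 6 (R)-N-[(3S)-5-oxodec-1-en-3-yl]-2-methylpropane-2-sulfinamide, via lithium hept-1-en-2-olate 5 (not isolated)
Conditions: LDA, THF, −78 °C; then 3, −78 °C; NH4Cl quench at −78 °C
Reagents that add atoms: none
Why: Kinetic deprotonation at the methyl group gives the terminal enolate, which should add 1,2 to the sulfinimine (Mannich-type addition) through a six-membered chair transition state with lithium bridging the enolate and sulfinyl oxygens, so that the (R)-sulfinyl group directs attack to the Si face of C=N and sets C2 as S.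

Step 3
Reactants: 6 sulfinamide
Product: 7 (3S)-3-aminodec-1-en-5-one hydrochloride
Conditions: HCl (4 M in dioxane), MeOH, 0 °C to rt
Reagents that add atoms: hydrogen chloride, Cl
Why: Acidic methanolysis of the N–S bond (sulfinamide cleavage) should release the primary amine as its hydrochloride without touching the ketone, the alkene or the stereocentre.

Step 4
Reactants: 8 ethyl (3R)-4-chloro-3-hydroxybutanoate
Product: 9 ethyl [(2R)-oxiran-2-yl]acetate
Conditions: Ag2O, MeCN, 60 °C, dark
Reagents that add atoms: none
Why: Silver(I)-assisted intramolecular etherification (halohydrin to epoxide) should close the oxirane under non-basic conditions that avoid isomerisation to the 4-hydroxycrotonate; the carbinol centre is not involved and stays R.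

Step 5
Reactants: 9 epoxy ester; 10 vinylmagnesium bromide
Product: 11 ethyl (3S)-3-hydroxyhex-5-enoate
Conditions: CuI (10 mol %), THF, −40 to −20 °C
Reagents that add atoms: none
Why: Copper-catalysed Grignard opening of the terminal epoxide at its unsubstituted carbon (SN2) should give the homoallylic alcohol with the ester intact at low temperature; the stereocentre is untouched, the descriptor changing from R to S only through the priority rules.

Step 6
Reactants: 11 hydroxy ester; 12 butane-1,4-diamine (5 equiv)
Product: 13 (3S)-N-(4-aminobutyl)-3-hydroxyhex-5-enamide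
Conditions: MeOH, 60 °C; excess diamine removed in vacuo
Reagents that add atoms: none
Why: Ester aminolysis by the primary amine, helped by the β-hydroxyl group, should give the amide, the large excess of the symmetrical diamine securing mono-acylation.

Step 7
Reactants: 13 amino amide; 14 methyl acrylate
Product: 16 methyl 3-[(tert-butoxycarbonyl)(4-{[(3S)-3-hydroxyhex-5-enoyl]amino}butyl)amino]propanoate, via secondary amino ester 15 (not isolated)
Conditions: methyl acrylate (1.05 equiv), MeOH, 0 °C to rt; then Boc2O, Et3N, rt
Reagents that add atoms: di-tert-butyl dicarbonate, CC(C)(C)OC(=O)OC(=O)OC(C)(C)C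
Why: Aza-Michael addition of the primary amine to the acrylate should stop at the mono-adduct at low temperature, and in situ carbamate formation (Boc protection) then caps the new secondary amine while the secondary alcohol and the amide stay free.

Step 8
Reactants: 16 hydroxy ester
Product: 17 methyl 3-[(tert-butoxycarbonyl)(4-{[(3S)-3-(methanesulfonyloxy)hex-5-enoyl]amino}butyl)amino]propanoate
Conditions: MsCl, Et3N, CH2Cl2, −10 °C
Reagents that add atoms: methanesulfonyl chloride, CS(=O)(=O)Cl
Why: O-Sulfonylation of the secondary alcohol (mesylation) proceeds with retention at C6 and should not touch the amide or carbamate nitrogens, low temperature suppressing β-elimination.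

Step 9
Reactants: 17 mesylate ester
Product: 18 tert-butyl (4-{[(3S)-3-(methanesulfonyloxy)hex-5-enoyl]amino}butyl)(3-oxopropyl)carbamate
Conditions: DIBAL-H (2.2 equiv), CH2Cl2, −78 °C; MeOH, then Rochelle salt
Reagents that add atoms: none
Why: Partial ester reduction by DIBAL-H at −78 °C should stop at the aldehyde through the aluminium hemiacetal, the extra equivalent being consumed by the amide N–H, while the secondary mesylate and the carbamate are inert at this temperature.

Step 10
Reactants: 7 amine hydrochloride; 18 aldehyde
Product: 20 tert-butyl (4-{[(3S)-3-(methanesulfonyloxy)hex-5-enoyl]amino}butyl)(3-{[(3S)-5-oxodec-1-en-3-yl]amino}propyl)carbamate, via aldimine 19 (not isolated)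
Conditions: Et3N (1 equiv), NaBH(OAc)3, ClCH2CH2Cl, 0 °C to rt
Reagents that add atoms: none
Why: Reductive amination: the free-based primary amine condenses with the aldehyde and the aldimine is reduced by triacetoxyborohydride, which should leave ketone, mesylate and alkenes untouched, α-branching of the amine preventing a second alkylation.

Step 11
Reactants: 20 acyclic diene amino mesylate
Product: 22 N-Boc-protected bicyclic lactam (target with a tert-butyl carbamate on the chain nitrogen), via Z-macrocyclic mesylate 21 (not isolated)
Conditions: Z-selective cyclometalated Ru nitrato catalyst (10 mol %), ClCH2CH2Cl (3 mM), 60 °C, static vacuum; then i-Pr2NEt, 60 °C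
Reagents that add atoms: none
Why: The Ru alkylidene should load at the unhindered allyl terminus and close the 17-membered perimeter ring onto the C2 vinyl group by ring-closing olefin metathesis (loss of ethylene), the cyclometalated catalyst enforcing a syn-substituted metallacyclobutane and hence the Z C3=C4 bond; in the Z ring N1 and C6 sit 1,6 across the olefin turn, so the secondary amine displaces the C6 mesylate transannularly by SN2. The closest known reaction types are Z-selective macrocyclic ring-closing metathesis and piperidine formation by amine cyclisation onto a secondary sulfonate. The macrocycle closes by metathesis, the tetrahydropyridine by 6-exo-tet transannular N-alkylation, and the 13-membered lactam is the loop that remains. No stereocentre is created from a prochiral atom: C6 is inverted stereospecifically (S to R) by backside attack and C2 is untouched, so the trans relationship follows from the two independently set centres. The step needs Z over E (catalyst control; an E macrocycle cannot close and stays behind as separable material), substitution over elimination (weakly acidic amide α-CH, hindered amine base, six-membered transition state) and N1 over the other nitrogens (chain amine masked as its Boc carbamate, amide nitrogen non-nucleophilic).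

Step 12
Reactants: 22 N-Boc bicyclic lactam
Product: 23 target CNP0183222.1
Conditions: TFA, CH2Cl2, 0 °C to rt; aq. K2CO3 work-up
Reagents that add atoms: none
Why: Acidolysis of the tert-butyl carbamate (Boc removal) should liberate the chain secondary amine, protonation of the amines suppressing retro-Michael opening at C2, and mild basic work-up should give the free base with both stereocentres unchanged.

Compound list
1 | acrolein | C=CC=O | starting material
2 | (R)-tert-butanesulfinamide | CC(C)(C)[S@@](=O)N | starting material
3 | (R,E)-N-(prop-2-en-1-ylidene)-2-methylpropane-2-sulfinamide | CC(C)(C)[S@@](=O)/N=C/C=C | intermediate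
4 | heptan-2-one | CCCCCC(C)=O | starting material
5 | lithium hept-1-en-2-olate | [Li+].[O-]C(=C)CCCCC | intermediate
6 | (R)-N-[(3S)-5-oxodec-1-en-3-yl]-2-methylpropane-2-sulfinamide | CCCCCC(=O)C[C@H](N[S@](=O)C(C)(C)C)C=C | intermediate
7 | (3S)-3-aminodec-1-en-5-one hydrochloride | CCCCCC(=O)C[C@H]([NH3+])C=C.[Cl-] | intermediate
8 | ethyl (3R)-4-chloro-3-hydroxybutanoate | CCOC(=O)C[C@@H](O)CCl | starting material
9 | ethyl [(2R)-oxiran-2-yl]acetate | CCOC(=O)C[C@@H]1CO1 | intermediate
10 | vinylmagnesium bromide | C=C[Mg]Br | starting material
11 | ethyl (3S)-3-hydroxyhex-5-enoate | CCOC(=O)C[C@@H](O)CC=C | intermediate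
12 | butane-1,4-diamine | NCCCCN | starting material
13 | (3S)-N-(4-aminobutyl)-3-hydroxyhex-5-enamide | NCCCCNC(=O)C[C@@H](O)CC=C | intermediate
14 | methyl acrylate | C=CC(=O)OC | starting material
15 | methyl 3-[(4-{[(3S)-3-hydroxyhex-5-enoyl]amino}butyl)amino]propanoate | COC(=O)CCNCCCCNC(=O)C[C@@H](O)CC=C | intermediate
16 | methyl 3-[(tert-butoxycarbonyl)(4-{[(3S)-3-hydroxyhex-5-enoyl]amino}butyl)amino]propanoate | COC(=O)CCN(CCCCNC(=O)C[C@@H](O)CC=C)C(=O)OC(C)(C)C | intermediate
17 | methyl 3-[(tert-butoxycarbonyl)(4-{[(3S)-3-(methanesulfonyloxy)hex-5-enoyl]amino}butyl)amino]propanoate | COC(=O)CCN(CCCCNC(=O)C[C@@H](OS(C)(=O)=O)CC=C)C(=O)OC(C)(C)C | intermediate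
18 | tert-butyl (4-{[(3S)-3-(methanesulfonyloxy)hex-5-enoyl]amino}butyl)(3-oxopropyl)carbamate | O=CCCN(CCCCNC(=O)C[C@@H](OS(C)(=O)=O)CC=C)C(=O)OC(C)(C)C | intermediate
19 | aldimine from 7 and 18 (E-configured C=N) | CCCCCC(=O)C[C@@H](C=C)/N=C/CCN(CCCCNC(=O)C[C@@H](OS(C)(=O)=O)CC=C)C(=O)OC(C)(C)C | intermediate
20 | tert-butyl (4-{[(3S)-3-(methanesulfonyloxy)hex-5-enoyl]amino}butyl)(3-{[(3S)-5-oxodec-1-en-3-yl]amino}propyl)carbamate | CCCCCC(=O)C[C@@H](C=C)NCCCN(CCCCNC(=O)C[C@@H](OS(C)(=O)=O)CC=C)C(=O)OC(C)(C)C | intermediate
21 | 17-membered (Z)-macrocyclic amino mesylate (ring N1–C2–C3=C4–C5–C6(OMs)–CH2–C(=O)NH–(CH2)4–N(Boc)–(CH2)3; C2 S with 2-oxoheptyl, C6 S) | CCCCCC(=O)C[C@H]1/C=C\C[C@H](OS(C)(=O)=O)CC(=O)NCCCCN(C(=O)OC(C)(C)C)CCCN1 | intermediate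
22 | N-Boc-protected bicyclic lactam (target carrying a tert-butyl carbamate on the chain nitrogen; C2 S, C6 R) | CCCCCC(=O)C[C@H]1C=CC[C@@H]2CC(=O)NCCCCN(C(=O)OC(C)(C)C)CCCN21 | intermediate
23 | CNP0183222.1: trans-(2S,6R) tetrahydropyridine fused through N1–C6 to the 13-membered spermidine lactam, 2-oxoheptyl at C2 | CCCCCC(=O)C[C@H]1C=CC[C@@H]2CC(=O)NCCCCNCCCN21 | target

Total step count: 12. Longest linear sequence: 9 steps (steps 4 to 12, from 8); the C2 branch (steps 1 to 3) joins at step 10.

Steps most likely to fail

1. Step 11. The macrocyclic metathesis may close with too little Z-selectivity, or the catalyst may be deactivated by the basic secondary amine, leaving an E macrocycle that cannot close or unreacted diene; elimination of the mesylate may also compete with substitution. The fallback forms the C–N bond first, runs the metathesis on the six-membered ring and closes the macrocycle last. It sets out from 18 and 7. The aldehyde of 18 is masked as the dimethyl acetal tert-butyl (3,3-dimethoxypropyl)(4-{[(3S)-3-(methanesulfonyloxy)hex-5-enoyl]amino}butyl)carbamate F1 (HC(OMe)3, PPTS, MeOH). Free-based 7 is then N-alkylated by the secondary mesylate of F1 with inversion (K2CO3, MeCN, 60 °C, no iodide) to give the diene secondary amine F2. Ring-closing metathesis of its tosylate salt (Hoveyda–Grubbs II, CH2Cl2, 40 °C) should close the tetrahydropyridine acetal F3, where no olefin geometry question arises. Mild acetal hydrolysis (PPTS, acetone–water) gives the amino aldehyde F4, and intramolecular reductive amination at high dilution (NaBH(OAc)3, ClCH2CH2Cl) closes the 13-membered ring and comes back to the route at 22.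

2. Step 2. Conjugate addition to the unsaturated sulfinimine, erosion of facial selectivity with the lithium enolate, or retro-Mannich reversal on warming may lower the yield or the diastereomeric purity at C2. The fallback sets out from 3. Addition of the chlorotitanium enolate of methyl acetate (LDA, ClTi(Oi-Pr)3, THF, −78 °C) should give methyl (3S)-3-{[(R)-tert-butylsulfinyl]amino}pent-4-enoate F5 through the same chelated chair. This is converted into the N-methoxy-N-methylamide F6 (MeNH(OMe)·HCl, i-PrMgCl, THF, −20 °C), and pentylmagnesium bromide (THF, 0 °C) then gives the ketone and comes back to the route at 6.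

3. Step 9. Over-reduction of the ester to the alcohol, or loss of the mesylate by elimination or reduction under the aluminium hydride conditions, may occur. The fallback sets out from 16 and defers mesylation. LiBH4 (THF, 0 °C to rt) reduces the ester fully to the diol tert-butyl (3-hydroxypropyl)(4-{[(3S)-3-hydroxyhex-5-enoyl]amino}butyl)carbamate F7. TEMPO/PhI(OAc)2 (CH2Cl2, rt) oxidises only the primary alcohol to the hydroxy aldehyde F8, and mesylation of the remaining secondary alcohol (MsCl, Et3N, CH2Cl2, −20 °C) comes back to the route at 18.

Further compounds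
F1 | step 11 | tert-butyl (3,3-dimethoxypropyl)(4-{[(3S)-3-(methanesulfonyloxy)hex-5-enoyl]amino}butyl)carbamate | COC(OC)CCN(CCCCNC(=O)C[C@@H](OS(C)(=O)=O)CC=C)C(=O)OC(C)(C)C
F2 | step 11 | tert-butyl (3,3-dimethoxypropyl)(4-{[(3R)-3-{[(3S)-5-oxodec-1-en-3-yl]amino}hex-5-enoyl]amino}butyl)carbamate | CCCCCC(=O)C[C@@H](C=C)N[C@H](CC=C)CC(=O)NCCCCN(CCC(OC)OC)C(=O)OC(C)(C)C
F3 | step 11 | tert-butyl (3,3-dimethoxypropyl)[4-({[(2R,6S)-6-(2-oxoheptyl)-1,2,3,6-tetrahydropyridin-2-yl]acetyl}amino)butyl]carbamate | CCCCCC(=O)C[C@H]1C=CC[C@H](CC(=O)NCCCCN(CCC(OC)OC)C(=O)OC(C)(C)C)N1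
F4 | step 11 | tert-butyl (3-oxopropyl)[4-({[(2R,6S)-6-(2-oxoheptyl)-1,2,3,6-tetrahydropyridin-2-yl]acetyl}amino)butyl]carbamate | CCCCCC(=O)C[C@H]1C=CC[C@H](CC(=O)NCCCCN(CCC=O)C(=O)OC(C)(C)C)N1
F5 | step 2 | methyl (3S)-3-{[(R)-tert-butylsulfinyl]amino}pent-4-enoate | COC(=O)C[C@H](N[S@](=O)C(C)(C)C)C=C
F6 | step 2 | (3S)-3-{[(R)-tert-butylsulfinyl]amino}-N-methoxy-N-methylpent-4-enamide | CON(C)C(=O)C[C@H](N[S@](=O)C(C)(C)C)C=C
F7 | step 9 | tert-butyl (3-hydroxypropyl)(4-{[(3S)-3-hydroxyhex-5-enoyl]amino}butyl)carbamate | OCCCN(CCCCNC(=O)C[C@@H](O)CC=C)C(=O)OC(C)(C)C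
F8 | step 9 | tert-butyl (4-{[(3S)-3-hydroxyhex-5-enoyl]amino}butyl)(3-oxopropyl)carbamate | O=CCCN(CCCCNC(=O)C[C@@H](O)CC=C)C(=O)OC(C)(C)C
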